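Everything hinges on disconnecting the Ca–Cd bond, the one link between two sp3 carbons inside the seven-membered ring: Ca (CH joining benzofuran ring A and formyl-bearing ring E) and Cd (CH joining resorcinol ring B and a 4-hydroxyphenyl group) are each flanked by two arenes. Forward, a nitrogen atom bridging Ca and Cd is excised from a dibenzo-fused azocine: an anomeric amide turns the NH into an isodiazene, N2 leaves, and the two diarylmethyl radicals pair up, shrinking the eight-membered ring to the carbocycle and fixing both stereocentres in one operation. The precursor is the hexamethylated azocine carrying the naringenin-derived trans-dihydrobenzofuran and ring E's aldehyde as dimethyl acetal.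

Key step: step 13

Labels: ring A is the benzo ring of the dihydrobenzofuran (C4 carries Ca, C6 an oxygen); C2 and C3 are the dihydrofuran CH groups (C2 bears the 4-oxygenated phenyl ring D, C3 bears ring B); ring C is the 4-oxygenated phenyl group on Cd.

Assumption: (2S)-naringenin is used as a single enantiomer, and the flavanone stage (steps 1 to 3) is kept free of strong base because flavanones racemise at C2 through reversible opening to the chalcone.

Step 1
Reactants: 1 (2S)-naringenin
Product: 2 (2S)-5-hydroxy-7-methoxy-2-(4-methoxyphenyl)chroman-4-one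
Conditions: CH2N2, Et2O/MeOH, 0 °C to rt
Reagents that add atoms: diazomethane, C=[N+]=[N-]
Why: O-methylation of phenols with diazomethane should alkylate the 7- and 4'-hydroxyls under neutral conditions while the 5-hydroxyl, hydrogen-bonded to the C4 carbonyl, stays free, and the absence of base avoids the chalcone pathway that would erode C2.

Step 2
Reactants: 2 (2S)-5-hydroxy-7-methoxy-2-(4-methoxyphenyl)chroman-4-one
Product: 3 (2S)-7-methoxy-2-(4-methoxyphenyl)-4-oxochroman-5-yl trifluoromethanesulfonate
Conditions: Tf2O, pyridine, CH2Cl2, 0 °C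
Reagents that add atoms: trifluoromethanesulfonic anhydride, O=S(=O)(OS(=O)(=O)C(F)(F)F)C(F)(F)F
Why: O-sulfonylation (triflate formation) of the remaining chelated phenol with a weak base at low temperature should leave C2 intact, and the triflate both shields the phenol from the oxidant of step 3 and serves as the later carbonylation handle.

Step 3
Reactants: 3 (2S)-7-methoxy-2-(4-methoxyphenyl)-4-oxochroman-5-yl trifluoromethanesulfonate
Product: 4 methyl (2S,3S)-6-methoxy-2-(4-methoxyphenyl)-4-(trifluoromethanesulfonyloxy)-2,3-dihydrobenzofuran-3-carboxylate (2,3-trans)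
Conditions: PhI(OAc)2, H2SO4, HC(OMe)3, rt; aqueous work-up
Reagents that add atoms: trimethyl orthoformate, COC(OC)OC; water, O
Why: in this hypervalent-iodine oxidative ring contraction of a flavanone (1,2-aryl shift) the enol ether formed in the orthoformate is attacked at C3 by the iodane anti to the C2 aryl group, ring A then migrates from C4 to C3 with inversion as iodobenzene departs, and the dialkoxycarbenium ion collapses to the methyl ester, so the 2,3-trans dihydrobenzofuran should form with C2 untouched.

Step 4
Reactants: 4 methyl (2S,3S)-6-methoxy-2-(4-methoxyphenyl)-4-(trifluoromethanesulfonyloxy)-2,3-dihydrobenzofuran-3-carboxylate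
Product: 5 (2S,3S)-6-methoxy-2-(4-methoxyphenyl)-4-(trifluoromethanesulfonyloxy)-2,3-dihydrobenzofuran-3-carboxylic acid
Conditions: Me3SnOH, 1,2-dichloroethane, 80 °C; then aq. HCl wash
Reagents that add atoms: trimethyltin hydroxide, C[Sn](C)(C)O
Why: ester cleavage with trimethyltin hydroxide is a neutral hydrolysis that should spare the aryl triflate and avoid the ester enolate, which could open the ring by β-elimination of the aryloxide.

Step 5
Reactants: 5 (2S,3S)-6-methoxy-2-(4-methoxyphenyl)-4-(trifluoromethanesulfonyloxy)-2,3-dihydrobenzofuran-3-carboxylic acid; 6 1-bromo-3,5-dimethoxybenzene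
Product: 7 (2S,3S)-3-(3,5-dimethoxyphenyl)-6-methoxy-2-(4-methoxyphenyl)-2,3-dihydrobenzofuran-4-yl trifluoromethanesulfonate
Conditions: Ir[dF(CF3)ppy]2(dtbbpy)PF6 (cat.), NiCl2·glyme (cat.), dtbbpy, Cs2CO3, DMF, blue LEDs, rt
Reagents that add atoms: none
Why: in this nickel/photoredox decarboxylative C(sp3)–C(sp2) cross-coupling the excited iridium complex oxidises the carboxylate, loss of CO2 gives the benzylic C3 radical, this is captured by the aryl–nickel species from 6 (bipyridine-ligated nickel inserts into the aryl bromide much faster than into the hindered aryl triflate), and reductive elimination on the face anti to the C2 aryl group should set C3 trans (S).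

Step 6
Reactants: 7 (2S,3S)-3-(3,5-dimethoxyphenyl)-6-methoxy-2-(4-methoxyphenyl)-2,3-dihydrobenzofuran-4-yl trifluoromethanesulfonate; 8 4-methoxybenzoyl chloride
Product: 9 (2S,3S)-3-[3,5-dimethoxy-2-(4-methoxybenzoyl)phenyl]-6-methoxy-2-(4-methoxyphenyl)-2,3-dihydrobenzofuran-4-yl trifluoromethanesulfonate
Conditions: SnCl4, CH2Cl2, −20 to 0 °C
Reagents that add atoms: none
Why: Friedel–Crafts acylation should take place on ring B, a 5-alkylresorcinol dimethyl ether and the most nucleophilic arene present (ring A is deactivated by the triflate), at the position ortho to the C3 substituent and para to a methoxy group in preference to the doubly flanked site between the two methoxy groups, and it is run before an aldehyde sits at C4 so that no carbonyl electrophile lies next to the still unsubstituted ring B.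

Step 7
Reactants: 9 (2S,3S)-3-[3,5-dimethoxy-2-(4-methoxybenzoyl)phenyl]-6-methoxy-2-(4-methoxyphenyl)-2,3-dihydrobenzofuran-4-yl trifluoromethanesulfonate
Product: 10 (2S,3S)-3-[3,5-dimethoxy-2-(4-methoxybenzoyl)phenyl]-6-methoxy-2-(4-methoxyphenyl)-2,3-dihydrobenzofuran-4-carbaldehyde
Conditions: Pd(OAc)2 (cat.), dppp, CO (1 atm), Et3SiH, Et3N, DMF, 70 °C
Reagents that add atoms: carbon monoxide, [C-]#[O+]
Why: palladium-catalysed reductive carbonylation (formylation) of an aryl triflate proceeds by oxidative addition, CO insertion and hydride transfer from the silane, and the hindered diaryl ketone should be inert to these conditions.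

Step 8
Reactants: 10 (2S,3S)-3-[3,5-dimethoxy-2-(4-methoxybenzoyl)phenyl]-6-methoxy-2-(4-methoxyphenyl)-2,3-dihydrobenzofuran-4-carbaldehyde
Product: 11 (R)-N-[(E)-{(2S,3S)-3-[3,5-dimethoxy-2-(4-methoxybenzoyl)phenyl]-6-methoxy-2-(4-methoxyphenyl)-2,3-dihydrobenzofuran-4-yl}methylidene]-2-methylpropane-2-sulfinamide
Conditions: (R)-tBuS(O)NH2, Ti(OEt)4, THF, rt
Reagents that add atoms: (R)-2-methylpropane-2-sulfinamide, CC(C)(C)[S@@](=O)N
Why: in this Ellman condensation Ti(OEt)4 acts as Lewis acid and water scavenger and only the aldehyde should form the (E)-N-sulfinyl imine, because the doubly ortho-substituted, electron-rich diaryl ketone does not condense at room temperature.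

Step 9
Reactants: 12 3-bromo-4-methoxybenzaldehyde
Product: 13 2-bromo-4-(dimethoxymethyl)-1-methoxybenzene
Conditions: HC(OMe)3, TsOH (cat.), MeOH, rt
Reagents that add atoms: trimethyl orthoformate, COC(OC)OC; methanol, CO
Why: acid-catalysed acetalisation driven by the orthoformate masks the aldehyde so that the aryl bromide can be turned into a Grignard reagent.

Step 10
Reactants: 11 the (R)-N-sulfinyl aldimine; 13 2-bromo-4-(dimethoxymethyl)-1-methoxybenzene
Product: 15 (R)-N-{(R)-[5-(dimethoxymethyl)-2-methoxyphenyl][(2S,3S)-3-[3,5-dimethoxy-2-(4-methoxybenzoyl)phenyl]-6-methoxy-2-(4-methoxyphenyl)-2,3-dihydrobenzofuran-4-yl]methyl}-2-methylpropane-2-sulfinamide, via arylmagnesium bromide 14 (not isolated)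
Conditions: 13, Mg, LiCl, THF, rt; then added to 11 in CH2Cl2, −48 to −20 °C; aq. NH4Cl
Reagents that add atoms: none
Why: diastereoselective 1,2-addition of an aryl Grignard reagent to an N-tert-butanesulfinyl aldimine in a non-coordinating solvent passes through a six-membered chelate that delivers ring E to the Si face of the (R)-sulfinyl imine, which should set Ca as (R), while the twisted, doubly ortho-substituted and electron-rich ketone should not compete at low temperature.

Step 11
Reactants: 15 the (R,R)-sulfinamide
Product: 16 {2-[(2S,3S)-4-{(R)-amino[5-(dimethoxymethyl)-2-methoxyphenyl]methyl}-6-methoxy-2-(4-methoxyphenyl)-2,3-dihydrobenzofuran-3-yl]-4,6-dimethoxyphenyl}(4-methoxyphenyl)methanone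
Conditions: HCl (4 M in dioxane), MeOH, 0 °C; then aq. NaHCO3
Reagents that add atoms: none
Why: acidic methanolysis of the sulfinamide S–N bond frees the primary amine, and in anhydrous methanol the dimethyl acetal can only undergo degenerate exchange.

Step 12
Reactants: 16 the (R)-amino ketone
Product: 18 azocine with the eight-membered ring Ca–NH–Cd–ring B–C3–ring A (Ca R; Cd S; C2 S; C3 S; ring E trans to ring C across NH; six methyl ethers; dimethyl acetal), via cyclic ketimine 17 (not isolated)
Conditions: Ti(OiPr)4, toluene, 80 °C; then NaBH4, MeOH, −20 °C to rt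
Reagents that add atoms: none
Why: in this intramolecular reductive amination Ti(OiPr)4 drives condensation of the Ca amine with the neighbouring ketone, which the adjacent C3 and C4 substituents hold close, to the eight-membered cyclic ketimine without touching the acetal, and borohydride should add to the face of the C=N bond that points away from ring A, leaving ring C pseudo-equatorial and trans to ring E, (S) at Cd.

Step 13
Reactants: 18 the azocine
Product: 22 vitisinol B hexamethyl ether dimethyl acetal (Ca R; Cd S; C2 S; C3 S), via N-amino-N-benzyloxy amide 19 (not isolated), via isodiazene 20 (not isolated), via Ca/Cd diradical 21 (not isolated)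
Conditions: N-(benzyloxy)-N-(pivaloyloxy)-4-(trifluoromethyl)benzamide (1.5 equiv), THF, 45 °C
Reagents that add atoms: none
Why: The secondary amine displaces pivalate at the amide nitrogen to give 19, whose benzyloxy group shifts to the carbonyl carbon with release of benzyl 4-(trifluoromethyl)benzoate and isodiazene 20; 20 extrudes N2 and the diradical 21, with one unpaired electron on Ca and one on Cd, collapses to the Ca–Cd bond. The closest known reaction type is the nitrogen deletion of secondary benzylic amines by anomeric amides, which is established for the ring contraction of cyclic amines. The seven-membered ring closes by intramolecular radical–radical recombination of a 1,7-diradical whose termini are kept within bonding distance by the ring A–C3–ring B backbone, not by addition to a π bond. Ca and Cd are set at the recombination under control of the resident C3 centre and the rigid trans-dihydrobenzofuran, which should favour the isomer with ring E and ring C both pseudo-equatorial and trans (Ca R, Cd S), and the trans amine reaches the same isomer by least motion. The step needs C–C recombination to outrun disproportionation, hydrogen abstraction from the solvent and coupling through aryl positions, which is secured because neither radical has a β-hydrogen, both are stabilised by two aryl groups and the tether keeps them paired.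

Step 14
Reactants: 22 vitisinol B hexamethyl ether dimethyl acetal
Product: 23 vitisinol B
Conditions: BBr3, CH2Cl2, −78 °C to rt; then H2O
Reagents that add atoms: none
Why: Lewis-acid ether cleavage with BBr3 should remove the six aryl methyl ethers and the dimethyl acetal in one operation, aqueous work-up releasing the phenols and the aldehyde, and a reversible ionisation of the benzylic C2–O bond would only return the more stable 2,3-trans ring because C3 is not affected.

Compound list

1 | (2S)-naringenin, (2S)-5,7-dihydroxy-2-(4-hydroxyphenyl)chroman-4-one | O=C1C[C@@H](c2ccc(O)cc2)Oc2cc(O)cc(O)c21 | starting material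
2 | (2S)-5-hydroxy-7-methoxy-2-(4-methoxyphenyl)chroman-4-one | O=C1C[C@@H](c2ccc(OC)cc2)Oc2cc(OC)cc(O)c21 | intermediate
3 | (2S)-7-methoxy-2-(4-methoxyphenyl)-4-oxochroman-5-yl trifluoromethanesulfonate | O=C1C[C@@H](c2ccc(OC)cc2)Oc2cc(OC)cc(OS(=O)(=O)C(F)(F)F)c21 | intermediate
4 | methyl (2S,3S)-6-methoxy-2-(4-methoxyphenyl)-4-(trifluoromethanesulfonyloxy)-2,3-dihydrobenzofuran-3-carboxylate (2,3-trans) | FC(F)(F)S(=O)(=O)Oc1cc(OC)cc2c1[C@H](C(=O)OC)[C@@H](c1ccc(OC)cc1)O2 | intermediate
5 | (2S,3S)-6-methoxy-2-(4-methoxyphenyl)-4-(trifluoromethanesulfonyloxy)-2,3-dihydrobenzofuran-3-carboxylic acid | FC(F)(F)S(=O)(=O)Oc1cc(OC)cc2c1[C@H](C(=O)O)[C@@H](c1ccc(OC)cc1)O2 | intermediate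
6 | 1-bromo-3,5-dimethoxybenzene | COc1cc(Br)cc(OC)c1 | starting material
7 | (2S,3S)-3-(3,5-dimethoxyphenyl)-6-methoxy-2-(4-methoxyphenyl)-2,3-dihydrobenzofuran-4-yl trifluoromethanesulfonate (2,3-trans) | FC(F)(F)S(=O)(=O)Oc1cc(OC)cc2c1[C@H](c1cc(OC)cc(OC)c1)[C@@H](c1ccc(OC)cc1)O2 | intermediate
8 | 4-methoxybenzoyl chloride | COc1ccc(C(Cl)=O)cc1 | starting material
9 | (2S,3S)-3-[3,5-dimethoxy-2-(4-methoxybenzoyl)phenyl]-6-methoxy-2-(4-methoxyphenyl)-2,3-dihydrobenzofuran-4-yl trifluoromethanesulfonate | FC(F)(F)S(=O)(=O)Oc1cc(OC)cc2c1[C@H](c1cc(OC)cc(OC)c1C(=O)c1ccc(OC)cc1)[C@@H](c1ccc(OC)cc1)O2 | intermediate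
10 | (2S,3S)-3-[3,5-dimethoxy-2-(4-methoxybenzoyl)phenyl]-6-methoxy-2-(4-methoxyphenyl)-2,3-dihydrobenzofuran-4-carbaldehyde | O=Cc1cc(OC)cc2c1[C@H](c1cc(OC)cc(OC)c1C(=O)c1ccc(OC)cc1)[C@@H](c1ccc(OC)cc1)O2 | intermediate
11 | (R)-N-[(E)-{(2S,3S)-3-[3,5-dimethoxy-2-(4-methoxybenzoyl)phenyl]-6-methoxy-2-(4-methoxyphenyl)-2,3-dihydrobenzofuran-4-yl}methylidene]-2-methylpropane-2-sulfinamide | CC(C)(C)[S@@](=O)/N=C/c1cc(OC)cc2c1[C@H](c1cc(OC)cc(OC)c1C(=O)c1ccc(OC)cc1)[C@@H](c1ccc(OC)cc1)O2 | intermediate
12 | 3-bromo-4-methoxybenzaldehyde | COc1ccc(C=O)cc1Br | starting material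
13 | 2-bromo-4-(dimethoxymethyl)-1-methoxybenzene | COc1ccc(C(OC)OC)cc1Br | intermediate
14 | [5-(dimethoxymethyl)-2-methoxyphenyl]magnesium bromide | COc1ccc(C(OC)OC)cc1[Mg]Br | intermediate (not isolated)
15 | (R)-N-{(R)-[5-(dimethoxymethyl)-2-methoxyphenyl][(2S,3S)-3-[3,5-dimethoxy-2-(4-methoxybenzoyl)phenyl]-6-methoxy-2-(4-methoxyphenyl)-2,3-dihydrobenzofuran-4-yl]methyl}-2-methylpropane-2-sulfinamide | COC(OC)c1ccc(OC)c([C@H](N[S@](=O)C(C)(C)C)c2cc(OC)cc3c2[C@H](c2cc(OC)cc(OC)c2C(=O)c2ccc(OC)cc2)[C@@H](c2ccc(OC)cc2)O3)c1 | intermediate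
16 | {2-[(2S,3S)-4-{(R)-amino[5-(dimethoxymethyl)-2-methoxyphenyl]methyl}-6-methoxy-2-(4-methoxyphenyl)-2,3-dihydrobenzofuran-3-yl]-4,6-dimethoxyphenyl}(4-methoxyphenyl)methanone | COC(OC)c1ccc(OC)c([C@H](N)c2cc(OC)cc3c2[C@H](c2cc(OC)cc(OC)c2C(=O)c2ccc(OC)cc2)[C@@H](c2ccc(OC)cc2)O3)c1 | intermediate
17 | cyclic ketimine of 16: eight-membered ring with a Cd=N double bond, Ca (R), C2 (S), C3 (S) | COC(OC)c1ccc(OC)c([C@H]2c3cc(OC)cc4c3[C@H](c3cc(OC)cc(OC)c3C(=N2)c2ccc(OC)cc2)[C@@H](c2ccc(OC)cc2)O4)c1 | intermediate (not isolated)
18 | dibenzo-fused azocine (ring Ca–NH–Cd–ring B–C3–ring A) with the trans-dihydrobenzofuran, six methyl ethers and the ring E dimethyl acetal; Ca (R), Cd (S), C2 (S), C3 (S); ring E and ring C trans across NH | COC(OC)c1ccc(OC)c([C@H]2c3cc(OC)cc4c3[C@H](c3cc(OC)cc(OC)c3[C@@H](N2)c2ccc(OC)cc2)[C@@H](c2ccc(OC)cc2)O4)c1 | intermediate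
19 | N-(benzyloxy)-4-(trifluoromethyl)benzamide carrying the azocine nitrogen of 18 on its amide nitrogen | COC(OC)c1ccc(OC)c([C@H]2c3cc(OC)cc4c3[C@H](c3cc(OC)cc(OC)c3[C@@H](N2N(OCc2ccccc2)C(=O)c2ccc(C(F)(F)F)cc2)c2ccc(OC)cc2)[C@@H](c2ccc(OC)cc2)O4)c1 | intermediate (not isolated)
20 | isodiazene (1,1-diazene) of 18: ring nitrogen bearing a terminal N | COC(OC)c1ccc(OC)c([C@H]2c3cc(OC)cc4c3[C@H](c3cc(OC)cc(OC)c3[C@@H]([N+]2=[N-])c2ccc(OC)cc2)[C@@H](c2ccc(OC)cc2)O4)c1 | intermediate (not isolated)
21 | 1,7-diradical with diarylmethyl radical centres at Ca and Cd; C2 (S), C3 (S) | COC(OC)c1ccc(OC)c([CH]c2cc(OC)cc3c2[C@H](c2cc(OC)cc(OC)c2[CH]c2ccc(OC)cc2)[C@@H](c2ccc(OC)cc2)O3)c1 | intermediate (not isolated)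
22 | vitisinol B hexamethyl ether dimethyl acetal; Ca (R), Cd (S), C2 (S), C3 (S) | COC(OC)c1ccc(OC)c([C@H]2c3cc(OC)cc4c3[C@H](c3cc(OC)cc(OC)c3[C@@H]2c2ccc(OC)cc2)[C@@H](c2ccc(OC)cc2)O4)c1 | intermediate
23 | vitisinol B; Ca (R), Cd (S), C2 (S), C3 (S) | O=Cc1ccc(O)c([C@H]2c3cc(O)cc4c3[C@H](c3cc(O)cc(O)c3[C@@H]2c2ccc(O)cc2)[C@@H](c2ccc(O)cc2)O4)c1 | target

Total step count: 14. Longest linear sequence: 13 steps (steps 1 to 8 and 10 to 14, from naringenin); step 9 is a one-step side branch.

Steps most likely to fail

Step 13. N–N bond formation at a nitrogen flanked by two diarylmethyl groups may be too slow, so that the anomeric amide decomposes before the isodiazene forms. In addition, the long-lived diradical may recombine with poor diastereoselectivity, although a Cd epimer of the amine would be expected to enter the same diradical. The fallback generates the isodiazene stepwise by classical chemistry and sets out from 18. Nitrosation with tert-butyl nitrite in THF at rt would give the N-nitrosoazocine F1. Reduction with LiAlH4 in THF at 0 °C would give the N-aminoazocine F2, a 1,1-disubstituted hydrazine. Oxidation of F2 with yellow HgO in ethanol, the established oxidation of N-amino amines to 1,1-diazenes, would produce isodiazene 20, which loses N2 and recombines, so the route is rejoined at 22.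

Step 12. Condensation at the doubly ortho-flanked ketone may stall, or hydride delivery to the cyclic ketimine may occur with poor facial selectivity. The fallback replaces carbonyl condensation by capture of a diarylmethyl cation and sets out from 16. LiAlH4 in THF at 0 °C would reduce the ketone to the amino diarylcarbinol F3, whose carbinol configuration is irrelevant. An Appel-type cyclodehydration (PPh3, CBr4, Et3N, CH2Cl2, high dilution, 0 °C to rt) would turn the hydroxyl into a leaving group. This ionises to the trimethoxy-stabilised cation at Cd, which the amine should capture intramolecularly on the less hindered face. The basic medium leaves the acetal alone, and the route is rejoined at 18.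

Step 5. Nickel may insert into the aryl triflate, the electron-rich C3 radical may dimerise or be over-oxidised, or trans selectivity may erode. The fallback switches from photochemical oxidation of the carboxylate to thermal reductive fragmentation of a redox-active ester and sets out from 5. N-hydroxyphthalimide, N,N'-diisopropylcarbodiimide and catalytic DMAP in CH2Cl2 would give the N-(acyloxy)phthalimide F4. Bromide 6 would be converted (Mg, LiCl, THF; then ZnCl2) into bis(3,5-dimethoxyphenyl)zinc F5. An iron-catalysed decarboxylative Negishi-type arylation (Fe(acac)3, dppBz, THF, rt), in which the aryl triflate is not expected to take part, would then rejoin the route at 7.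

Further compounds
F1 | step 13 | N-nitroso derivative of azocine 18 | COC(OC)c1ccc(OC)c([C@H]2c3cc(OC)cc4c3[C@H](c3cc(OC)cc(OC)c3[C@@H](N2N=O)c2ccc(OC)cc2)[C@@H](c2ccc(OC)cc2)O4)c1
F2 | step 13 | N-amino derivative of azocine 18 | COC(OC)c1ccc(OC)c([C@H]2c3cc(OC)cc4c3[C@H](c3cc(OC)cc(OC)c3[C@@H](N2N)c2ccc(OC)cc2)[C@@H](c2ccc(OC)cc2)O4)c1
F3 | step 12 | amino diarylcarbinol from reduction of the ketone of 16 (carbinol centre as a mixture) | COC(OC)c1ccc(OC)c([C@H](N)c2cc(OC)cc3c2[C@H](c2cc(OC)cc(OC)c2C(O)c2ccc(OC)cc2)[C@@H](c2ccc(OC)cc2)O3)c1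
F4 | step 5 | N-hydroxyphthalimide ester of acid 5 | FC(F)(F)S(=O)(=O)Oc1cc(OC)cc2c1[C@H](C(=O)ON1C(=O)c3ccccc3C1=O)[C@@H](c1ccc(OC)cc1)O2
F5 | step 5 | bis(3,5-dimethoxyphenyl)zinc | COc1cc([Zn]c2cc(OC)cc(OC)c2)cc(OC)c1
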